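## Retrosynthetic overview

1. Target ⇒ one global hydrogenolysis (five O-benzyl groups and a C8–Br blocking group) of a protected fisetinidol–gallocatechin dimer.
2. Key disconnection: the C4(upper)–C6(lower) interflavan bond ⇒ a fisetinidol C4 quinone methide/cation (released from (+)-mollisacacidin by visible-light-gated ionisation) plus a gallocatechin nucleophile whose C8 is blocked. The 3,4-trans (4α) centre is set by the existing C2/C3 centres.
3. Mollisacacidin ⇒ (2R,3R)-fustin (ketone reduction). The nucleophile ⇒ (+)-gallocatechin (phenol benzylation, then C8 bromination).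
4. No ring is built: both chroman ring systems are bought intact with their C2/C3 stereocentres, and the two halves are joined last.

Assumption: (2R,3R)-fustin and (+)-gallocatechin are bought as the single natural enantiomers, and the merocyanine photoacid catalyst is bought or prepared beforehand (it is a catalyst and is not counted as a step).

## Route

Step 1
Reactants: 1 (2R,3R)-fustin
Product: 2 (+)-mollisacacidin, (2R,3S,4R)-2-(3,4-dihydroxyphenyl)chromane-3,4,7-triol
Conditions: NaBH4 (2 equiv), EtOH, 0 °C → rt, N2; aq NH4Cl to pH ~6, EtOAc extraction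
Reagents that add atoms: none
Why: Borohydride ketone reduction of a dihydroflavonol, with axial hydride attack giving mainly the all-equatorial 2,3-trans-3,4-trans diol; C2 and C3 come from 1, and the C4 configuration does not matter because C4 is re-ionised in step 4.

Step 2
Reactants: 3 (+)-gallocatechin; 4 benzyl bromide
Product: 5 5,7,3',4',5'-penta-O-benzyl-(+)-gallocatechin (3-OH free; 2R,3S)
Conditions: BnBr (5.5 equiv), K2CO3 (6 equiv), degassed DMF, 0 °C → rt, Ar
Reagents that add atoms: benzyl bromide, BrCc1ccccc1
Why: Williamson etherification in which K2CO3 deprotonates only the five phenols and not the secondary 3-OH, so C2 and C3 are untouched.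

Step 3
Reactants: 5 5,7,3',4',5'-penta-O-benzyl-(+)-gallocatechin; 6 N-bromosuccinimide
Product: 7 8-bromo-5,7,3',4',5'-penta-O-benzyl-(+)-gallocatechin (2R,3S)
Conditions: NBS (1.05 equiv), CH2Cl2, −78 °C → 0 °C, dark
Reagents that add atoms: N-bromosuccinimide, O=C1CCC(=O)N1Br
Why: Electrophilic aromatic bromination of the most electron-rich (phloroglucinol-type) ring, which in 5,7-di-O-benzyl flavan-3-ols goes selectively to C8 and so leaves C6 as the only open nucleophilic A-ring position.

Step 4
Reactants: 2 (+)-mollisacacidin; 7 8-bromo-5,7,3',4',5'-penta-O-benzyl-(+)-gallocatechin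
Product: 9 lower-unit 8-bromo-5,7,3',4',5'-penta-O-benzyl derivative of the target (upper unit 2R,3S,4S; lower unit 2R,3S), via fisetinidol A-ring para-quinone methide 8 (not isolated)
Conditions: 2-[(E)-2-(2-hydroxyphenyl)ethenyl]-3,3-dimethyl-1-(3-sulfonatopropyl)-3H-indolium (merocyanine photoacid, 10 mol %), 450 nm LEDs, MeCN–CH2Cl2 (3:1), 20 °C, Ar; 2 added over 6 h to 7 (3 equiv)
Reagents that add atoms: none
Why: Proposed new method: a visible-light-gated, photoacid-catalysed dehydrative interflavan Friedel–Crafts coupling. Under 450 nm light the merocyanine closes to its spiropyran and releases a sulfonic-acid-strength proton, which ionises the doubly donor-stabilised C4–OH of 2 (7-OH para, O1 ortho) to quinone methide 8 and its conjugate acid. C6 of 7, the only open A-ring position because C8 carries Br, attacks this on the face anti to the C3–OH of the half-chair with the 2-aryl group equatorial, so the 3,4-trans (4α, 4S) centre is set by the purchased C2/C3 centres. The acid reverts in the dark, the aryl bromide and benzyl ethers do not absorb at 450 nm, and any water adduct simply re-ionises. The closest known reactions are the thermal dilute-acid coupling of flavan-3,4-diols with flavan-3-ols and photoacid-catalysed Friedel–Crafts and glycosylation reactions of other alcohols and acetals.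

Step 5
Reactants: 9 lower-unit 8-bromo-5,7,3',4',5'-penta-O-benzyl derivative of the target
Product: 10 target
Conditions: H2 (1 atm), 20% Pd(OH)2/C, Et3N (1.5 equiv), THF–MeOH (1:1), rt; filter under Ar, lyophilise
Reagents that add atoms: none
Why: Palladium-catalysed hydrogenolysis cleaves the five benzyl ethers and, with Et3N as HBr scavenger, the aryl C–Br bond in the same operation, while the 5-deoxy interflavan bond and all five stereocentres are inert.

## Compound list

1 | (2R,3R)-fustin, (2R,3R)-2-(3,4-dihydroxyphenyl)-3,7-dihydroxy-2,3-dihydrochromen-4-one (2,3-trans) | Oc1ccc2c(c1)O[C@H](c1ccc(O)c(O)c1)[C@@H](O)C2=O | starting material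
2 | (+)-mollisacacidin, (2R,3S,4R)-2-(3,4-dihydroxyphenyl)chromane-3,4,7-triol (2,3-trans-3,4-trans) | Oc1ccc2c(c1)O[C@H](c1ccc(O)c(O)c1)[C@@H](O)[C@@H]2O | intermediate
3 | (+)-gallocatechin, (2R,3S)-2-(3,4,5-trihydroxyphenyl)chromane-3,5,7-triol | Oc1cc(O)c2C[C@H](O)[C@@H](c3cc(O)c(O)c(O)c3)Oc2c1 | starting material
4 | benzyl bromide | BrCc1ccccc1 | starting material
5 | 5,7,3',4',5'-penta-O-benzyl-(+)-gallocatechin (2R,3S; 3-OH free) | c1ccccc1COc1cc(OCc2ccccc2)c2C[C@H](O)[C@@H](c3cc(OCc4ccccc4)c(OCc4ccccc4)c(OCc4ccccc4)c3)Oc2c1 | intermediate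
6 | N-bromosuccinimide | O=C1CCC(=O)N1Br | starting material
7 | 8-bromo-5,7,3',4',5'-penta-O-benzyl-(+)-gallocatechin (2R,3S) | c1ccccc1COc1cc(OCc2ccccc2)c2C[C@H](O)[C@@H](c3cc(OCc4ccccc4)c(OCc4ccccc4)c(OCc4ccccc4)c3)Oc2c1Br | intermediate
8 | fisetinidol A-ring para-quinone methide, (2R,3S)-2-(3,4-dihydroxyphenyl)-3-hydroxy-2,3-dihydro-7H-chromen-7-one | O=C1C=CC2=C[C@H](O)[C@@H](c3ccc(O)c(O)c3)OC2=C1 | intermediate
9 | lower-unit 8-bromo-5,7,3',4',5'-penta-O-benzyl derivative of the target (upper 2R,3S,4S; lower 2R,3S) | Oc1ccc2c(c1)O[C@H](c1ccc(O)c(O)c1)[C@@H](O)[C@@H]2c1c(OCc3ccccc3)c(Br)c2c(c1OCc3ccccc3)C[C@H](O)[C@@H](c1cc(OCc3ccccc3)c(OCc3ccccc3)c(OCc3ccccc3)c1)O2 | intermediate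
10 | target (upper 2R,3S,4S; lower 2R,3S) | Oc1ccc2c(c1)O[C@H](c1ccc(O)c(O)c1)[C@@H](O)[C@@H]2c1c(O)cc2c(c1O)C[C@H](O)[C@@H](c1cc(O)c(O)c(O)c1)O2 | target

## Summary

Total step count: 5. Longest linear sequence: 4 steps (3 → 5 → 7 → 9 → 10).

Three steps most likely to fail:

Step 4 (the proposed photoacid coupling). The risks are too little light-generated acidity or catalyst solubility in the organic medium, self-condensation of 2 through its own resorcinol ring, and a modest 4α:4β ratio (about 4:1 is expected, with the 4β isomer removed by chromatography of 9). The fallback uses known chemistry and sets out from 2. Benzyl mercaptan in acetic acid converts 2 into 4α-benzylsulfanylfisetinidol F1. The C4–S bond is then activated thermally with the thiophilic Lewis acid AgBF4 in THF at 0 °C in the presence of 7 (3 equiv). This comes back to the route at 9.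

Step 5 (one-pot removal of five benzyl ethers and the aryl bromide). The risks are incomplete debromination and base-promoted autoxidation of the pyrogallol-containing product. The fallback sets out from 9. The bromine is removed first by radical chain reduction (Bu3SnH, AIBN, toluene–THF, 80 °C) to give the lower-unit 5,7,3',4',5'-penta-O-benzyl derivative of the target, F2. The benzyl ethers are then hydrogenolysed without any base (H2, Pd/C, EtOAc–MeOH). This comes back to the route at 10.

Step 2 (five-fold benzylation of a pyrogallol-containing flavan-3-ol). The risks are air oxidation, C-benzylation and C2 epimerisation under base. The fallback sets out from 3 and replaces base-mediated alkylation by a neutral redox-condensation etherification (Mitsunobu: BnOH, PPh3, DIAD, THF, 0 °C → rt). Only the acidic phenols act as pronucleophiles, so 5 is formed directly. It comes back to the route at 5 and makes no new compound (F0).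

## Further compounds

F1 | step 4 | 4α-benzylsulfanylfisetinidol, (2R,3R,4R)-4-(benzylsulfanyl)-2-(3,4-dihydroxyphenyl)chromane-3,7-diol | Oc1ccc2c(c1)O[C@H](c1ccc(O)c(O)c1)[C@@H](O)[C@@H]2SCc1ccccc1
F2 | step 5 | lower-unit 5,7,3',4',5'-penta-O-benzyl derivative of the target | Oc1ccc2c(c1)O[C@H](c1ccc(O)c(O)c1)[C@@H](O)[C@@H]2c1c(OCc3ccccc3)cc2c(c1OCc3ccccc3)C[C@H](O)[C@@H](c1cc(OCc3ccccc3)c(OCc3ccccc3)c(OCc3ccccc3)c1)O2
F0 | step 2 | none | none
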